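## Structural features

The target is a trans-fused bicyclo[5.3.0]decene of the daucane type: cyclopentane ring A (C1 to C5) and cycloheptene ring B (C1, C5 to C10) share the C1–C5 bond. Six stereocentres surround that bond: the quaternary, methyl-bearing C1 is flanked by C2 (acetate), C10 (allylic alcohol) and C5 (H), and C5 is flanked by C4 (tertiary carbinol with isopropyl) and C6 (4-methoxybenzoate). The C1 methyl, C10–OH and C4–OH lie on one face; H5, C2–OAc, C6–OAr and the isopropyl group lie on the other (1S,2S,4R,5S,6S,10S). Four oxygens of four kinds must be told apart: a tertiary alcohol, a free secondary allylic alcohol next to the quaternary centre, an acetate and an aryl ester. The allylic C10 alcohol with the C8=C9 alkene (ionisation, allylic shift), the tertiary alcohol (dehydration) and the two esters (migration, hydrolysis) are fragile, so acid and strong base are unwelcome late. The real difficulty is the quaternary C1 with three stereogenic neighbours inside a seven-membered ring. The feature used is that C8=C9 is γ,δ to the carbonyl-level carbon C2 on C1 (C2–C1–C10–C9=C8) while C8 is tied back to C1 through C7–C6–C5. That is the retron of a Claisen rearrangement of a seven-membered lactone (O–C8) whose ketene acetal carbon is C1.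

## Logic of the disconnections

**39 back to 36.** The C10 benzylic C–O bond, the C6 acyl C–O bond and the C6 silyl O–Si bond are cut in this order. The four oxygens are differentiated by timing, not by selective reagents. The forward steps must acylate a hindered secondary alcohol beside a free tertiary one and remove the benzyl-type ether without touching two esters.

**36 back to 34.** The C2 acyl C–O bond and then the C2–H bond are cut, leading to a C2 ketone. This removes the need to control C2 in the ring-closing step. The forward reduction must bring hydride to the face of the C1 methyl, which only a delivery from the C4 hydroxyl can do.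

**34 back to 32.** The C4–isopropyl bond is cut after a redox adjustment at C2. The ring then presents a ketone whose α face is shielded by the angular methyl. The forward step needs a non-basic isopropyl nucleophile.

**32 back to 28.** The C2–C3 bond is cut (aldol), then the functional groups are traced back through 31, 30 and 29 to the acid. This takes ring A off and leaves a monocyclic cycloheptene acid. The forward aldol needs a kinetic methyl ketone enolate beside a non-enolisable aldehyde.

**28 back to 25, via 27 and 26.** The C1–C10 bond is cut and O–C8 is reconnected. The carbocycle becomes a seven-membered lactone, the quaternary centre becomes an enolisable lactone α-carbon, and C1 and C10 become consequences of C8 and of a Z enol ether. The forward step needs a boat-shaped (3,3) shift in competition with ionisation of a tertiary allylic ester.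

**25 back to 22, via 24.** The alkene is taken back to an alkyne, then the lactone acyl C–O bond and the C8–CH3 bond are cut. Methyl is made the last group to enter at C8, because the incoming group goes anti to the C6 oxygen. With an alkynyl ketone this gives the required C8 epimer; adding the acetylide to a C8 methyl ketone would give the opposite one. The forward step needs 1,2-addition to an alkoxy ynone and closure of a hindered lactone.

**22 back to 15 and 18.** The C8–C9 bond is cut between an acyl chloride and an alkoxyacetylide. The acyl partner carries a second ester that must survive, hence a zinc reagent with palladium catalysis.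

**15 back to 9, via 13 and 11.** The C8 acid is traced to a C8 methyl ketone, and C2 and C8 are reconnected as a ring alkene. The ring methyl serves only to differentiate the two ozonolysis termini (ketone against aldehyde) and is then degraded. The forward degradation needs regioselective enolisation at the methyl group.

**9 back to 3 and 4, via 8, 7, 6 and 5.** After protecting-group changes, the C1–C5 and C6–C7 bonds are cut (Diels–Alder). C5 and C6 come trans from an E dienophile; the enantiomer is selected by an enzyme because the dienophile has no precedent in asymmetric catalysis.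

**3 back to 1 and 2; 18 back to 16 and 17.** The enol ester C–O bond and the vinyl ether C–O bond are cut; all four are commercial.

## Other disconnections considered

**Alternative 1:** The C1–C5 bond of ring A is traced to a six-membered α-diazo ketone A1. Forward, irradiation in methanol expels N2, the quaternary C1 shifts from the acyl carbon to the carbene carbon with retention, and the ketene is trapped as ester A2.
- In favour: C1, C2 and C4 are set on a six-membered template, and the isopropyl carbinol is present from the start. On ring A this plan is better than the chosen one, which needs a Grignard addition and a redox correction at C2.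
- Against: C5 is fixed only by protonation of an ester enol. All of ring B, with C6, C10 and the trisubstituted alkene, must still be built onto a crowded cyclopentane by several C–C bond formations.
- Comparison: equal in reliability of the key step (both are known ring contractions). Worse in step economy, and the quaternary centre gives no help in setting C10.

**Alternative 2:** C6–C7 and C1–C10 are cut. Forward, a dirhodium tetracarboxylate such as Rh2(OAc)4 turns vinyl diazoester A3 into a carbenoid that cyclopropanates the CH2=C(CH3) end of siloxydiene A4; the cis-divinylcyclopropane then rearranges to A5.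
- In favour: two C–C bonds, ring B and the C8=C9 alkene arise in one convergent catalytic step. On bond count and convergence this is better than the chosen plan.
- Against: the Cope step must create the quaternary C1 from a fully substituted vinyl terminus. A5 as formulated has the C10 oxygen trans to the C1 methyl, which is the C10 epimer of the target and would need an inversion. C6 carries a methoxycarbonyl carbon that must be degraded to oxygen. The tetrasubstituted C5=C6 alkene must still be turned into cis C5–H and C6–O.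
- Comparison: the ring-forming step is shorter, but the corrections after it outweigh the gain. The chosen plan delivers C1, C5, C6 and C10 in their final configuration.

**Alternative 3:** C7–C8 is cut. Forward, zerovalent palladium inserts into the C–I bond of the Z alkenyl iodide A6, the methyl ketone enolate (C7) couples, and reductive elimination gives A7.
- In favour: all five stereocentres are in place and untouched, C6 arrives as a ketone, and no acid-labile enol ether is needed. On functional-group robustness at the ring-closing stage it is the equal or the better of the chosen plan.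
- Against: A6 requires C1 (quaternary), C2, C4, C5 and C10 to be assembled on a lone cyclopentane, which is the problem the Claisen shift solves. Seven-membered closure by enolate alkenylation is less favourable than five or six. The base can enolise towards C5 (epimerisation, loss of the C4 silyloxy group). The β,γ-unsaturated ketone can conjugate. Reduction at C6 must bring hydride from the face of the angular methyl.
- Comparison: similar length after ring closure, clearly longer before it.

Key step: step 14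

**Remarks on the chemistry**
- The skeleton numbering C1 to C10 is used for all intermediates. Racemates 5 to 7 are written as pairs of enantiomers in their SMILES.
- The configurations of 26 and 28 were checked against the target and are consistent: C5 S, C6 S, C8 R in 26; C1 S, C10 S in 28.
- The corrections made are the order of the two additions at C8 (steps 9, 11 and 12) and the C10 configuration noted for A5.

## Steps

Step 1
Reactants: 1 but-3-yn-2-one; 2 acetic acid
Product: 3 (E)-3-oxobut-1-en-1-yl acetate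
Conditions: DABCO (5 mol %), CH2Cl2, 0 °C → rt
Reagents that add atoms: none
Why: Amine-catalysed conjugate addition of a carboxylic acid to an ynone (oxa-Michael addition); the E enol ester is the thermodynamic product under the reversible catalysis, and no stereocentre is formed.

Step 2
Reactants: 3 (E)-3-oxobut-1-en-1-yl acetate; 4 (E)-2-methylpenta-1,3-diene
Product: 5 rac-(1S,5S,6S)-6-acetyl-3,5-dimethylcyclohex-3-en-1-yl acetate
Conditions: EtAlCl2 (0.2 equiv), CH2Cl2, −78 → −20 °C
Reagents that add atoms: none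
Why: Lewis-acid-promoted Diels–Alder reaction; both methyl groups make the CH2 terminus of the diene its nucleophilic end, which bonds to the β-carbon of the enone, so the acetyl carbon (C5) ends next to the methyl-bearing C1 and 1,4 to the ring methyl. The E geometry of 3 is carried suprafacially into the trans relation of acetyl and acetoxy (C5/C6), and the endo rule puts the C1 methyl cis to the acetyl group (a centre erased in step 14); the adduct is racemic.

Step 3
Reactants: 5 rac-(1S,5S,6S)-6-acetyl-3,5-dimethylcyclohex-3-en-1-yl acetate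
Product: 6 rac-(1S,5S,6S)-3,5-dimethyl-6-(2-methyl-1,3-dioxolan-2-yl)cyclohex-3-en-1-yl acetate
Conditions: Me3SiOCH2CH2OSiMe3, Me3SiOTf (cat.), CH2Cl2, −78 → −20 °C
Reagents that add atoms: 1,2-bis(trimethylsilyloxy)ethane C[Si](C)(C)OCCO[Si](C)(C)C
Why: Aprotic ketalisation with the bis-silyl ether of ethylene glycol under silyl triflate catalysis, mild enough not to eliminate the β-acetoxy group; no stereocentre is touched.

Step 4
Reactants: 6 rac-(1S,5S,6S)-3,5-dimethyl-6-(2-methyl-1,3-dioxolan-2-yl)cyclohex-3-en-1-yl acetate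
Product: 7 rac-(1S,5S,6S)-3,5-dimethyl-6-(2-methyl-1,3-dioxolan-2-yl)cyclohex-3-en-1-ol
Conditions: K2CO3, MeOH, rt
Reagents that add atoms: none
Why: Base-catalysed transesterification; with the ketone masked the acetate is no longer β to a carbonyl group, so elimination cannot compete.

Step 5
Reactants: 7 rac-(1S,5S,6S)-3,5-dimethyl-6-(2-methyl-1,3-dioxolan-2-yl)cyclohex-3-en-1-ol
Product: 8 (1S,5S,6S)-3,5-dimethyl-6-(2-methyl-1,3-dioxolan-2-yl)cyclohex-3-en-1-ol
Conditions: Amano lipase PS (Burkholderia cepacia), vinyl acetate, t-BuOMe, 30 °C, to slightly beyond half conversion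
Reagents that add atoms: none
Why: Lipase-catalysed kinetic resolution by enantioselective transesterification; by the usual preference of this enzyme class the (1R)-carbinol, whose larger carbinol substituent is the dioxolane-bearing ring carbon, is acylated and the (1S,5S,6S)-alcohol stays behind. Running slightly past half conversion should secure its enantiopurity.

Step 6
Reactants: 8 (1S,5S,6S)-3,5-dimethyl-6-(2-methyl-1,3-dioxolan-2-yl)cyclohex-3-en-1-ol
Product: 9 tert-butyl{[(1S,5S,6S)-3,5-dimethyl-6-(2-methyl-1,3-dioxolan-2-yl)cyclohex-3-en-1-yl]oxy}dimethylsilane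
Conditions: t-BuMe2SiOTf, 2,6-lutidine, CH2Cl2, −78 → 0 °C
Reagents that add atoms: tert-butyldimethylsilyl trifluoromethanesulfonate CC(C)(C)[Si](C)(C)OS(=O)(=O)C(F)(F)F
Why: Silylation of a hindered secondary alcohol with the silyl triflate and a hindered pyridine base; no stereocentre is affected.

Step 7
Reactants: 9 tert-butyl{[(1S,5S,6S)-3,5-dimethyl-6-(2-methyl-1,3-dioxolan-2-yl)cyclohex-3-en-1-yl]oxy}dimethylsilane
Product: 11 (2R,3S,4S)-4-(tert-butyldimethylsilyloxy)-2-methyl-3-(2-methyl-1,3-dioxolan-2-yl)-6-oxoheptanoic acid, via keto aldehyde 10 (not isolated)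
Conditions: O3, CH2Cl2/MeOH, −78 °C; Me2S; then NaClO2, NaH2PO4, 2-methylbut-2-ene, t-BuOH/H2O, 0 °C → rt
Reagents that add atoms: ozone [O-][O+]=O; sodium chlorite [Na+].[O-]Cl=O
Why: Ozonolysis of the trisubstituted ring alkene gives the C8 methyl ketone and the C2 aldehyde, which are thereby differentiated; the Pinnick oxidation takes the aldehyde to the acid without touching ketone, silyl ether or ketal. Epimerisation of C1 at the aldehyde stage would be inconsequential.

Step 8
Reactants: 11 (2R,3S,4S)-4-(tert-butyldimethylsilyloxy)-2-methyl-3-(2-methyl-1,3-dioxolan-2-yl)-6-oxoheptanoic acid; 12 phenol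
Product: 13 phenyl (2R,3S,4S)-4-(tert-butyldimethylsilyloxy)-2-methyl-3-(2-methyl-1,3-dioxolan-2-yl)-6-oxoheptanoate
Conditions: EDC·HCl, DMAP (cat.), CH2Cl2, 0 °C → rt
Reagents that add atoms: none
Why: Carbodiimide esterification; the phenyl ester is inert to the organozinc and Grignard reagents used at low temperature but is a good acyl donor towards the tertiary alkoxide of step 12.

Step 9
Reactants: 13 phenyl (2R,3S,4S)-4-(tert-butyldimethylsilyloxy)-2-methyl-3-(2-methyl-1,3-dioxolan-2-yl)-6-oxoheptanoate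
Product: 15 (3S,4S,5R)-3-(tert-butyldimethylsilyloxy)-5-methyl-4-(2-methyl-1,3-dioxolan-2-yl)-6-oxo-6-phenoxyhexanoic acid, via silyl enol ether 14 (not isolated)
Conditions: LDA, Me3SiCl (in situ), THF, −78 °C; non-aqueous work-up; then O3, CH2Cl2, −78 °C; Me2S; aqueous work-up
Reagents that add atoms: ozone [O-][O+]=O
Why: Kinetic deprotonation of the methyl ketone at its methyl group with in situ silylation gives the terminal silyl enol ether, whose ozonolysis cleaves C8–CH3 to the carboxylic acid (silyl ester, hydrolysed on work-up), a known degradation of methyl ketones. C8 thereby becomes an acyl carbon, so that the alkynyl group can be attached before the methyl group.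

Step 10
Reactants: 16 4-methoxybenzyl alcohol; 17 trichloroethylene
Product: 18 1-{[(E)-1,2-dichloroethenyl]oxymethyl}-4-methoxybenzene
Conditions: KH, THF, 0 °C; then trichloroethylene, 0 °C → rt
Reagents that add atoms: none
Why: The potassium alkoxide adds to dichloroacetylene formed in situ from trichloroethylene (elimination–addition, trans addition), which gives the E dichlorovinyl ether, the standard precursor of an alkoxyacetylide.

Step 11
Reactants: 15 (3S,4S,5R)-3-(tert-butyldimethylsilyloxy)-5-methyl-4-(2-methyl-1,3-dioxolan-2-yl)-6-oxo-6-phenoxyhexanoic acid; 18 1-{[(E)-1,2-dichloroethenyl]oxymethyl}-4-methoxybenzene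
Product: 22 phenyl (2R,3S,4S)-4-(tert-butyldimethylsilyloxy)-8-[(4-methoxybenzyl)oxy]-2-methyl-3-(2-methyl-1,3-dioxolan-2-yl)-6-oxooct-7-ynoate, via acid chloride 19 (not isolated), via lithium alkoxyacetylide 20 (not isolated), via chlorozinc alkoxyacetylide 21 (not isolated)
Conditions: 15: 1-chloro-N,N,2-trimethylprop-1-en-1-amine, CH2Cl2, 0 °C; 18: n-BuLi (2.1 equiv), THF, −78 → −40 °C, then ZnCl2, −78 → 0 °C; combine, Pd(PPh3)4 (5 mol %), THF, 0 °C
Reagents that add atoms: none
Why: The acid is converted into its chloride under neutral conditions; n-BuLi turns 18 into the lithium alkoxyacetylide by elimination and chlorine–lithium exchange, and after transmetalation to zinc the acetylide is acylated under zerovalent palladium catalysis (Negishi acylation). This ketone synthesis cannot over-add and leaves the phenyl ester alone.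

Step 12
Reactants: 22 phenyl (2R,3S,4S)-4-(tert-butyldimethylsilyloxy)-8-[(4-methoxybenzyl)oxy]-2-methyl-3-(2-methyl-1,3-dioxolan-2-yl)-6-oxooct-7-ynoate
Product: 24 (3R,4S,5S,7R)-5-(tert-butyldimethylsilyloxy)-7-{[(4-methoxybenzyl)oxy]ethynyl}-3,7-dimethyl-4-(2-methyl-1,3-dioxolan-2-yl)oxepan-2-one, via bromomagnesium alkoxide 23 (not isolated)
Conditions: MeMgBr, CH2Cl2/Et2O, −78 °C; then THF, −78 → 20 °C
Reagents that add atoms: methylmagnesium bromide C[Mg]Br
Why: Hard Grignard reagents add 1,2 to alkoxy ynones as they do to β-alkoxy enones; with the slim alkynyl group on the carbonyl the β-silyloxy ketone behaves like a β-alkoxy aldehyde, so methyl enters anti to the C6–O dipole (1,3-induction, the same sense as a magnesium chelate) and C8 becomes R, with C6–O and C8–O syn along C5 to C9. The tertiary alkoxide then displaces phenoxide in a 7-exo-trig acyl transfer; adding the acetylide to a C8 methyl ketone instead would send the alkynyl group to that same face and give the other C8 epimer.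

Step 13
Reactants: 24 (3R,4S,5S,7R)-5-(tert-butyldimethylsilyloxy)-7-{[(4-methoxybenzyl)oxy]ethynyl}-3,7-dimethyl-4-(2-methyl-1,3-dioxolan-2-yl)oxepan-2-one
Product: 25 (3R,4S,5S,7R)-5-(tert-butyldimethylsilyloxy)-7-{(Z)-2-[(4-methoxybenzyl)oxy]ethenyl}-3,7-dimethyl-4-(2-methyl-1,3-dioxolan-2-yl)oxepan-2-one
Conditions: H2 (1 atm), Pd/CaCO3/Pb(OAc)2, quinoline, EtOAc/Et3N, 0 °C
Reagents that add atoms: none
Why: Semi-hydrogenation over lead-poisoned palladium is a syn addition and gives the Z enol ether; the amine keeps the medium basic, which protects the enol ether and the tertiary allylic lactone from ionisation. The benzyl-type alkynyl ether is kept cold until this step because such ethers rearrange on heating.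

Step 14
Reactants: 25 (3R,4S,5S,7R)-5-(tert-butyldimethylsilyloxy)-7-{(Z)-2-[(4-methoxybenzyl)oxy]ethenyl}-3,7-dimethyl-4-(2-methyl-1,3-dioxolan-2-yl)oxepan-2-one
Product: 28 (1S,2S,6S,7S)-6-(tert-butyldimethylsilyloxy)-2-[(4-methoxybenzyl)oxy]-1,4-dimethyl-7-(2-methyl-1,3-dioxolan-2-yl)cyclohept-3-ene-1-carboxylic acid, via silyl ketene acetal 26 (not isolated), via trimethylsilyl ester 27 (not isolated)
Conditions: KN(SiMe3)2, Me3SiCl/Et3N (premixed), THF/toluene, −78 °C; then −78 → 60 °C; aqueous work-up at pH 5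
Reagents that add atoms: none
Why: KN(SiMe3)2 removes the C1 proton of 25 at −78 °C in the presence of Me3SiCl and the enolate is silylated on oxygen to 26, whose C1=C2 geometry is fixed by the ring; on warming, 26 undergoes a concerted suprafacial (3,3) sigmatropic shift that breaks O–C8 and forms C1–C10, giving 27 and, after hydrolysis, 28. The closest known reaction type is the Ireland–Claisen ring contraction of ω-alkenyl lactone silyl ketene acetals to cycloalkene carboxylic acids. Ring B is closed as a seven-membered carbocycle between the ketene acetal carbon C1 and the enol ether terminus C10, which are already joined by the C5–C6–C7 bridge, so only a boat-shaped transition state is possible. C1 is controlled by C8: the alkenyl arm lies on the lactone face that carries the C5 substituent and can reach C1 only from there, which puts the C1 methyl cis to C4 (the later trans ring fusion). C10 is controlled by the Z enol ether: in the boat the alkoxy group sits in the inside position and ends cis to the C1 methyl. The step needs chemoselective α-deprotonation of the lactone (the acetyl group is masked and C5–H is not acidified), O-silylation instead of C-silylation (in situ quench), and a pericyclic instead of an ionic course (aprotic, amine-buffered, no Lewis acid), because heterolysis of the tertiary C8–O bond would erase the C8 and Z information. The silyloxy donor on the ketene acetal and the alkoxy group on C10 both lower the barrier, which should offset the strain of the boat.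

Step 15
Reactants: 28 (1S,2S,6S,7S)-6-(tert-butyldimethylsilyloxy)-2-[(4-methoxybenzyl)oxy]-1,4-dimethyl-7-(2-methyl-1,3-dioxolan-2-yl)cyclohept-3-ene-1-carboxylic acid
Product: 29 [(1R,2S,6S,7S)-6-(tert-butyldimethylsilyloxy)-2-[(4-methoxybenzyl)oxy]-1,4-dimethyl-7-(2-methyl-1,3-dioxolan-2-yl)cyclohept-3-en-1-yl]methanol
Conditions: LiAlH4, THF, 0 → 40 °C
Reagents that add atoms: none
Why: Hydride reduction of the hindered acid to the neopentyl alcohol; silyl ether, ketal, benzyl-type ether and the isolated alkene are inert (the C1 descriptor changes by priority only).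

Step 16
Reactants: 29 [(1R,2S,6S,7S)-6-(tert-butyldimethylsilyloxy)-2-[(4-methoxybenzyl)oxy]-1,4-dimethyl-7-(2-methyl-1,3-dioxolan-2-yl)cyclohept-3-en-1-yl]methanol
Product: 30 (1S,2S,6S,7S)-6-(tert-butyldimethylsilyloxy)-2-[(4-methoxybenzyl)oxy]-1,4-dimethyl-7-(2-methyl-1,3-dioxolan-2-yl)cyclohept-3-ene-1-carbaldehyde
Conditions: Dess–Martin periodinane, NaHCO3, CH2Cl2, 0 °C → rt
Reagents that add atoms: none
Why: Dess–Martin oxidation to the non-enolisable aldehyde under buffered conditions that keep the ketal.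

Step 17
Reactants: 30 (1S,2S,6S,7S)-6-(tert-butyldimethylsilyloxy)-2-[(4-methoxybenzyl)oxy]-1,4-dimethyl-7-(2-methyl-1,3-dioxolan-2-yl)cyclohept-3-ene-1-carbaldehyde
Product: 31 (1S,2S,6S,7S)-7-acetyl-6-(tert-butyldimethylsilyloxy)-2-[(4-methoxybenzyl)oxy]-1,4-dimethylcyclohept-3-ene-1-carbaldehyde
Conditions: PPTS, acetone/H2O, 45 °C
Reagents that add atoms: water O
Why: Acid-catalysed ketal hydrolysis under conditions mild enough for the secondary silyl ether and the benzyl-type ether; the aldehyde has no α-hydrogen and cannot enolise.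

Step 18
Reactants: 31 (1S,2S,6S,7S)-7-acetyl-6-(tert-butyldimethylsilyloxy)-2-[(4-methoxybenzyl)oxy]-1,4-dimethylcyclohept-3-ene-1-carbaldehyde
Product: 32 (1R,5S,6S,10S)-6-(tert-butyldimethylsilyloxy)-2-hydroxy-10-[(4-methoxybenzyl)oxy]-1,8-dimethyl-4-oxobicyclo[5.3.0]dec-8-ene (skeleton numbering; C2 epimers)
Conditions: LDA, THF, −78 °C; AcOH quench at −78 °C
Reagents that add atoms: none
Why: Intramolecular aldol addition: the kinetic lithium enolate of the methyl ketone (C3) adds to the C2 aldehyde and closes ring A, the mode of cyclisation of 1,4-dicarbonyl compounds (enolate carbon and its carbonyl carbon both in the new five-membered ring). The cold quench avoids dehydration; C2 forms as a mixture that steps 20 and 21 correct, and C5 is not deprotonated under kinetic conditions.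

Step 19
Reactants: 32 (1R,5S,6S,10S)-6-(tert-butyldimethylsilyloxy)-2-hydroxy-10-[(4-methoxybenzyl)oxy]-1,8-dimethyl-4-oxobicyclo[5.3.0]dec-8-ene (skeleton numbering; C2 epimers)
Product: 33 (1R,4R,5S,6S,10S)-6-(tert-butyldimethylsilyloxy)-2,4-dihydroxy-4-isopropyl-10-[(4-methoxybenzyl)oxy]-1,8-dimethylbicyclo[5.3.0]dec-8-ene (skeleton numbering; C2 epimers)
Conditions: i-PrMgCl, CeCl3, THF, −78 °C
Reagents that add atoms: isopropylmagnesium chloride CC(C)[Mg]Cl
Why: Organocerium addition, which suppresses enolisation and reduction of the ketone; the reagent attacks C4 anti to the angular C1 methyl, which shields the α face of ring A in a 1,3 relation, so isopropyl ends cis to H5 and the hydroxyl cis to the C1 methyl (4R). The free C2 hydroxyl consumes one equivalent of reagent.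

Step 20
Reactants: 33 (1R,4R,5S,6S,10S)-6-(tert-butyldimethylsilyloxy)-2,4-dihydroxy-4-isopropyl-10-[(4-methoxybenzyl)oxy]-1,8-dimethylbicyclo[5.3.0]dec-8-ene (skeleton numbering; C2 epimers)
Product: 34 (1S,4R,5S,6S,10S)-6-(tert-butyldimethylsilyloxy)-4-hydroxy-4-isopropyl-10-[(4-methoxybenzyl)oxy]-1,8-dimethyl-2-oxobicyclo[5.3.0]dec-8-ene (skeleton numbering)
Conditions: Dess–Martin periodinane, NaHCO3, CH2Cl2, 0 °C
Reagents that add atoms: none
Why: Dess–Martin oxidation of the secondary C2 alcohol; the tertiary C4 alcohol is inert, and the neutral conditions avoid retro-aldol cleavage of the β-hydroxy ketone.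

Step 21
Reactants: 34 (1S,4R,5S,6S,10S)-6-(tert-butyldimethylsilyloxy)-4-hydroxy-4-isopropyl-10-[(4-methoxybenzyl)oxy]-1,8-dimethyl-2-oxobicyclo[5.3.0]dec-8-ene (skeleton numbering)
Product: 35 (1R,2S,4R,5S,6S,10S)-6-(tert-butyldimethylsilyloxy)-2,4-dihydroxy-4-isopropyl-10-[(4-methoxybenzyl)oxy]-1,8-dimethylbicyclo[5.3.0]dec-8-ene (skeleton numbering)
Conditions: Me4NBH(OAc)3, MeCN/AcOH, −30 → 0 °C
Reagents that add atoms: none
Why: Evans–Saksena reduction: the C4 hydroxyl exchanges an acetate on boron and delivers hydride intramolecularly to the α face of the C2 ketone, giving the 2,4-anti diol (2S). An external hydride would come from the β face, anti to the C1 methyl, and give the wrong epimer.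

Step 22
Reactants: 35 (1R,2S,4R,5S,6S,10S)-6-(tert-butyldimethylsilyloxy)-2,4-dihydroxy-4-isopropyl-10-[(4-methoxybenzyl)oxy]-1,8-dimethylbicyclo[5.3.0]dec-8-ene (skeleton numbering)
Product: 36 (1R,2S,4R,5S,6S,10S)-2-acetoxy-6-(tert-butyldimethylsilyloxy)-4-hydroxy-4-isopropyl-10-[(4-methoxybenzyl)oxy]-1,8-dimethylbicyclo[5.3.0]dec-8-ene (skeleton numbering)
Conditions: Ac2O, Et3N, DMAP (cat.), CH2Cl2, 0 °C → rt
Reagents that add atoms: acetic anhydride CC(=O)OC(C)=O
Why: DMAP-catalysed acetylation; only the secondary C2 hydroxyl reacts, the tertiary C4 hydroxyl does not under these conditions.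

Step 23
Reactants: 36 (1R,2S,4R,5S,6S,10S)-2-acetoxy-6-(tert-butyldimethylsilyloxy)-4-hydroxy-4-isopropyl-10-[(4-methoxybenzyl)oxy]-1,8-dimethylbicyclo[5.3.0]dec-8-ene (skeleton numbering)
Product: 37 (1R,2S,4R,5S,6S,10S)-2-acetoxy-4,6-dihydroxy-4-isopropyl-10-[(4-methoxybenzyl)oxy]-1,8-dimethylbicyclo[5.3.0]dec-8-ene (skeleton numbering)
Conditions: Bu4NF, AcOH, THF, 0 → 40 °C
Reagents that add atoms: none
Why: Fluoride cleavage of the silyl ether, buffered with acetic acid so that the acetate neither migrates nor is cleaved.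

Step 24
Reactants: 37 (1R,2S,4R,5S,6S,10S)-2-acetoxy-4,6-dihydroxy-4-isopropyl-10-[(4-methoxybenzyl)oxy]-1,8-dimethylbicyclo[5.3.0]dec-8-ene (skeleton numbering)
Product: 38 (1R,2S,4R,5S,6S,10S)-2-acetoxy-4-hydroxy-4-isopropyl-6-(4-methoxybenzoyloxy)-10-[(4-methoxybenzyl)oxy]-1,8-dimethylbicyclo[5.3.0]dec-8-ene (skeleton numbering)
Conditions: 4-methoxybenzoyl chloride, Et3N, DMAP, CH2Cl2, rt
Reagents that add atoms: 4-methoxybenzoyl chloride COc1ccc(cc1)C(Cl)=O
Why: DMAP-catalysed acylation of the secondary C6 hydroxyl; the tertiary C4 hydroxyl stays free.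

Step 25
Reactants: 38 (1R,2S,4R,5S,6S,10S)-2-acetoxy-4-hydroxy-4-isopropyl-6-(4-methoxybenzoyloxy)-10-[(4-methoxybenzyl)oxy]-1,8-dimethylbicyclo[5.3.0]dec-8-ene (skeleton numbering)
Product: 39 (1S,2S,4R,5S,6S,10S)-2-acetoxy-4,10-dihydroxy-4-isopropyl-6-(4-methoxybenzoyloxy)-1,8-dimethylbicyclo[5.3.0]dec-8-ene (skeleton numbering; CNP0261832.1)
Conditions: DDQ, CH2Cl2/pH 7 buffer, 0 °C
Reagents that add atoms: none
Why: Oxidative cleavage of the 4-methoxybenzyl ether by DDQ (hydride abstraction, then hydrolysis of the hemiacetal) under neutral conditions that leave both esters, the alkene and the tertiary alcohol untouched.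

## Compound list

1 | but-3-yn-2-one | CC(=O)C#C | starting material
2 | acetic acid | CC(=O)O | starting material
3 | (E)-3-oxobut-1-en-1-yl acetate | CC(=O)/C=C/OC(C)=O | intermediate
4 | (E)-2-methylpenta-1,3-diene | C=C(C)/C=C/C | starting material
5 | rac-(1S,5S,6S)-6-acetyl-3,5-dimethylcyclohex-3-en-1-yl acetate | CC(=O)O[C@H]1CC(C)=C[C@H](C)[C@@H]1C(C)=O.CC(=O)O[C@@H]1CC(C)=C[C@@H](C)[C@H]1C(C)=O | intermediate
6 | rac-(1S,5S,6S)-3,5-dimethyl-6-(2-methyl-1,3-dioxolan-2-yl)cyclohex-3-en-1-yl acetate | CC(=O)O[C@H]1CC(C)=C[C@H](C)[C@@H]1C2(C)OCCO2.CC(=O)O[C@@H]1CC(C)=C[C@@H](C)[C@H]1C2(C)OCCO2 | intermediate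
7 | rac-(1S,5S,6S)-3,5-dimethyl-6-(2-methyl-1,3-dioxolan-2-yl)cyclohex-3-en-1-ol | O[C@H]1CC(C)=C[C@H](C)[C@@H]1C2(C)OCCO2.O[C@@H]1CC(C)=C[C@@H](C)[C@H]1C2(C)OCCO2 | intermediate
8 | (1S,5S,6S)-3,5-dimethyl-6-(2-methyl-1,3-dioxolan-2-yl)cyclohex-3-en-1-ol | O[C@H]1CC(C)=C[C@H](C)[C@@H]1C2(C)OCCO2 | intermediate
9 | tert-butyl{[(1S,5S,6S)-3,5-dimethyl-6-(2-methyl-1,3-dioxolan-2-yl)cyclohex-3-en-1-yl]oxy}dimethylsilane | CC(C)(C)[Si](C)(C)O[C@H]1CC(C)=C[C@H](C)[C@@H]1C2(C)OCCO2 | intermediate
10 | (2R,3S,4S)-4-(tert-butyldimethylsilyloxy)-2-methyl-3-(2-methyl-1,3-dioxolan-2-yl)-6-oxoheptanal | CC(=O)C[C@H](O[Si](C)(C)C(C)(C)C)[C@@H](C1(C)OCCO1)[C@@H](C)C=O | intermediate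
11 | (2R,3S,4S)-4-(tert-butyldimethylsilyloxy)-2-methyl-3-(2-methyl-1,3-dioxolan-2-yl)-6-oxoheptanoic acid | CC(=O)C[C@H](O[Si](C)(C)C(C)(C)C)[C@@H](C1(C)OCCO1)[C@@H](C)C(=O)O | intermediate
12 | phenol | Oc1ccccc1 | starting material
13 | phenyl (2R,3S,4S)-4-(tert-butyldimethylsilyloxy)-2-methyl-3-(2-methyl-1,3-dioxolan-2-yl)-6-oxoheptanoate | CC(=O)C[C@H](O[Si](C)(C)C(C)(C)C)[C@@H](C1(C)OCCO1)[C@@H](C)C(=O)Oc1ccccc1 | intermediate
14 | phenyl (2R,3S,4S)-4-(tert-butyldimethylsilyloxy)-2-methyl-3-(2-methyl-1,3-dioxolan-2-yl)-6-(trimethylsilyloxy)hept-6-enoate | C=C(O[Si](C)(C)C)C[C@H](O[Si](C)(C)C(C)(C)C)[C@@H](C1(C)OCCO1)[C@@H](C)C(=O)Oc1ccccc1 | intermediate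
15 | (3S,4S,5R)-3-(tert-butyldimethylsilyloxy)-5-methyl-4-(2-methyl-1,3-dioxolan-2-yl)-6-oxo-6-phenoxyhexanoic acid | OC(=O)C[C@H](O[Si](C)(C)C(C)(C)C)[C@@H](C1(C)OCCO1)[C@@H](C)C(=O)Oc1ccccc1 | intermediate
16 | 4-methoxybenzyl alcohol | COc1ccc(CO)cc1 | starting material
17 | trichloroethylene | ClC=C(Cl)Cl | starting material
18 | 1-{[(E)-1,2-dichloroethenyl]oxymethyl}-4-methoxybenzene | COc1ccc(CO/C(Cl)=C\Cl)cc1 | intermediate
19 | phenyl (2R,3S,4S)-4-(tert-butyldimethylsilyloxy)-6-chloro-2-methyl-3-(2-methyl-1,3-dioxolan-2-yl)-6-oxohexanoate | ClC(=O)C[C@H](O[Si](C)(C)C(C)(C)C)[C@@H](C1(C)OCCO1)[C@@H](C)C(=O)Oc1ccccc1 | intermediate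
20 | lithium [(4-methoxybenzyl)oxy]acetylide | [Li]C#COCc1ccc(OC)cc1 | intermediate
21 | chloro{[(4-methoxybenzyl)oxy]ethynyl}zinc | Cl[Zn]C#COCc1ccc(OC)cc1 | intermediate
22 | phenyl (2R,3S,4S)-4-(tert-butyldimethylsilyloxy)-8-[(4-methoxybenzyl)oxy]-2-methyl-3-(2-methyl-1,3-dioxolan-2-yl)-6-oxooct-7-ynoate | COc1ccc(COC#CC(=O)C[C@H](O[Si](C)(C)C(C)(C)C)[C@@H](C2(C)OCCO2)[C@@H](C)C(=O)Oc2ccccc2)cc1 | intermediate
23 | bromomagnesium alkoxide of phenyl (2R,3S,4S,6R)-4-(tert-butyldimethylsilyloxy)-6-hydroxy-8-[(4-methoxybenzyl)oxy]-2,6-dimethyl-3-(2-methyl-1,3-dioxolan-2-yl)oct-7-ynoate | COc1ccc(COC#C[C@](C)(O[Mg]Br)C[C@H](O[Si](C)(C)C(C)(C)C)[C@@H](C2(C)OCCO2)[C@@H](C)C(=O)Oc2ccccc2)cc1 | intermediate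
24 | (3R,4S,5S,7R)-5-(tert-butyldimethylsilyloxy)-7-{[(4-methoxybenzyl)oxy]ethynyl}-3,7-dimethyl-4-(2-methyl-1,3-dioxolan-2-yl)oxepan-2-one | C[C@H]1C(=O)O[C@@](C)(C#COCc2ccc(OC)cc2)C[C@H](O[Si](C)(C)C(C)(C)C)[C@H]1C3(C)OCCO3 | intermediate
25 | (3R,4S,5S,7R)-5-(tert-butyldimethylsilyloxy)-7-{(Z)-2-[(4-methoxybenzyl)oxy]ethenyl}-3,7-dimethyl-4-(2-methyl-1,3-dioxolan-2-yl)oxepan-2-one | C[C@H]1C(=O)O[C@@](C)(/C=C\OCc2ccc(OC)cc2)C[C@H](O[Si](C)(C)C(C)(C)C)[C@H]1C3(C)OCCO3 | intermediate
26 | (4S,5S,7R)-5-(tert-butyldimethylsilyloxy)-7-{(Z)-2-[(4-methoxybenzyl)oxy]ethenyl}-3,7-dimethyl-4-(2-methyl-1,3-dioxolan-2-yl)-2-(trimethylsilyloxy)-4,5,6,7-tetrahydrooxepine | CC1=C(O[Si](C)(C)C)O[C@@](C)(/C=C\OCc2ccc(OC)cc2)C[C@H](O[Si](C)(C)C(C)(C)C)[C@H]1C3(C)OCCO3 | intermediate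
27 | trimethylsilyl (1S,2S,6S,7S)-6-(tert-butyldimethylsilyloxy)-2-[(4-methoxybenzyl)oxy]-1,4-dimethyl-7-(2-methyl-1,3-dioxolan-2-yl)cyclohept-3-ene-1-carboxylate | CC(C)(C)[Si](C)(C)O[C@H]1CC(C)=C[C@H](OCc2ccc(OC)cc2)[C@@](C)(C(=O)O[Si](C)(C)C)[C@@H]1C3(C)OCCO3 | intermediate
28 | (1S,2S,6S,7S)-6-(tert-butyldimethylsilyloxy)-2-[(4-methoxybenzyl)oxy]-1,4-dimethyl-7-(2-methyl-1,3-dioxolan-2-yl)cyclohept-3-ene-1-carboxylic acid | CC(C)(C)[Si](C)(C)O[C@H]1CC(C)=C[C@H](OCc2ccc(OC)cc2)[C@@](C)(C(=O)O)[C@@H]1C3(C)OCCO3 | intermediate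
29 | [(1R,2S,6S,7S)-6-(tert-butyldimethylsilyloxy)-2-[(4-methoxybenzyl)oxy]-1,4-dimethyl-7-(2-methyl-1,3-dioxolan-2-yl)cyclohept-3-en-1-yl]methanol | CC(C)(C)[Si](C)(C)O[C@H]1CC(C)=C[C@H](OCc2ccc(OC)cc2)[C@@](C)(CO)[C@@H]1C3(C)OCCO3 | intermediate
30 | (1S,2S,6S,7S)-6-(tert-butyldimethylsilyloxy)-2-[(4-methoxybenzyl)oxy]-1,4-dimethyl-7-(2-methyl-1,3-dioxolan-2-yl)cyclohept-3-ene-1-carbaldehyde | CC(C)(C)[Si](C)(C)O[C@H]1CC(C)=C[C@H](OCc2ccc(OC)cc2)[C@@](C)(C=O)[C@@H]1C3(C)OCCO3 | intermediate
31 | (1S,2S,6S,7S)-7-acetyl-6-(tert-butyldimethylsilyloxy)-2-[(4-methoxybenzyl)oxy]-1,4-dimethylcyclohept-3-ene-1-carbaldehyde | CC(C)(C)[Si](C)(C)O[C@H]1CC(C)=C[C@H](OCc2ccc(OC)cc2)[C@@](C)(C=O)[C@@H]1C(C)=O | intermediate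
32 | (1R,5S,6S,10S)-6-(tert-butyldimethylsilyloxy)-2-hydroxy-10-[(4-methoxybenzyl)oxy]-1,8-dimethyl-4-oxobicyclo[5.3.0]dec-8-ene (skeleton numbering; C2 epimers) | CC(C)(C)[Si](C)(C)O[C@H]1CC(C)=C[C@H](OCc2ccc(OC)cc2)[C@@]3(C)C(O)CC(=O)[C@H]13 | intermediate
33 | (1R,4R,5S,6S,10S)-6-(tert-butyldimethylsilyloxy)-2,4-dihydroxy-4-isopropyl-10-[(4-methoxybenzyl)oxy]-1,8-dimethylbicyclo[5.3.0]dec-8-ene (skeleton numbering; C2 epimers) | CC(C)(C)[Si](C)(C)O[C@H]1CC(C)=C[C@H](OCc2ccc(OC)cc2)[C@@]3(C)C(O)C[C@@](O)(C(C)C)[C@H]13 | intermediate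
34 | (1S,4R,5S,6S,10S)-6-(tert-butyldimethylsilyloxy)-4-hydroxy-4-isopropyl-10-[(4-methoxybenzyl)oxy]-1,8-dimethyl-2-oxobicyclo[5.3.0]dec-8-ene (skeleton numbering) | CC(C)(C)[Si](C)(C)O[C@H]1CC(C)=C[C@H](OCc2ccc(OC)cc2)[C@@]3(C)C(=O)C[C@@](O)(C(C)C)[C@H]13 | intermediate
35 | (1R,2S,4R,5S,6S,10S)-6-(tert-butyldimethylsilyloxy)-2,4-dihydroxy-4-isopropyl-10-[(4-methoxybenzyl)oxy]-1,8-dimethylbicyclo[5.3.0]dec-8-ene (skeleton numbering) | CC(C)(C)[Si](C)(C)O[C@H]1CC(C)=C[C@H](OCc2ccc(OC)cc2)[C@@]3(C)[C@@H](O)C[C@@](O)(C(C)C)[C@H]13 | intermediate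
36 | (1R,2S,4R,5S,6S,10S)-2-acetoxy-6-(tert-butyldimethylsilyloxy)-4-hydroxy-4-isopropyl-10-[(4-methoxybenzyl)oxy]-1,8-dimethylbicyclo[5.3.0]dec-8-ene (skeleton numbering) | CC(C)(C)[Si](C)(C)O[C@H]1CC(C)=C[C@H](OCc2ccc(OC)cc2)[C@@]3(C)[C@@H](OC(C)=O)C[C@@](O)(C(C)C)[C@H]13 | intermediate
37 | (1R,2S,4R,5S,6S,10S)-2-acetoxy-4,6-dihydroxy-4-isopropyl-10-[(4-methoxybenzyl)oxy]-1,8-dimethylbicyclo[5.3.0]dec-8-ene (skeleton numbering) | O[C@H]1CC(C)=C[C@H](OCc2ccc(OC)cc2)[C@@]3(C)[C@@H](OC(C)=O)C[C@@](O)(C(C)C)[C@H]13 | intermediate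
38 | (1R,2S,4R,5S,6S,10S)-2-acetoxy-4-hydroxy-4-isopropyl-6-(4-methoxybenzoyloxy)-10-[(4-methoxybenzyl)oxy]-1,8-dimethylbicyclo[5.3.0]dec-8-ene (skeleton numbering) | COc1ccc(cc1)C(=O)O[C@H]1CC(C)=C[C@H](OCc2ccc(OC)cc2)[C@@]3(C)[C@@H](OC(C)=O)C[C@@](O)(C(C)C)[C@H]13 | intermediate
39 | (1S,2S,4R,5S,6S,10S)-2-acetoxy-4,10-dihydroxy-4-isopropyl-6-(4-methoxybenzoyloxy)-1,8-dimethylbicyclo[5.3.0]dec-8-ene (skeleton numbering; CNP0261832.1) | COc1ccc(C(=O)O[C@H]2CC(C)=C[C@H](O)[C@@]3(C)[C@@H](OC(C)=O)C[C@@](O)(C(C)C)[C@H]23)cc1 | target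

## Step count and least certain steps

Total step count: 25. Longest linear sequence: 24 (steps 1 to 9 and 11 to 25; step 10 is a one-step side branch).

**Step 14 (key step).** The boat-shaped transition state places the Z alkoxy group in the inside position, eclipsed with C5 and close to the dioxolane. The shift may therefore be slow, and ionisation of the tertiary, alkoxy-stabilised allylic C8–O bond or ketene formation from the enolate could take over, with loss of the C8 and Z information. Fallback, from 11 back to 28, keeps the (3,3) logic but removes the boat and the ionisable ester: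
- 11 is methylenated at C8 (Ph3P=CH2 on the lithium carboxylate) to (2R,3S,4S)-4-(tert-butyldimethylsilyloxy)-2,6-dimethyl-3-(2-methyl-1,3-dioxolan-2-yl)hept-6-enoic acid F1.
- Acetylide 20 and paraformaldehyde give 3-[(4-methoxybenzyl)oxy]prop-2-yn-1-ol F2, which is semi-hydrogenated over Pd/CaCO3/Pb(OAc)2 to (Z)-3-[(4-methoxybenzyl)oxy]prop-2-en-1-ol F3.
- Carbodiimide esterification of F1 with F3 gives (Z)-3-[(4-methoxybenzyl)oxy]prop-2-en-1-yl (2R,3S,4S)-4-(tert-butyldimethylsilyloxy)-2,6-dimethyl-3-(2-methyl-1,3-dioxolan-2-yl)hept-6-enoate F4.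
- The acyclic Ireland–Claisen rearrangement of F4 (chair) forms C1–C10 and gives the diene acid, 28 opened between C8 and C9 with a C10 vinyl and a C8 isopropenyl terminus, F5.
- Ring-closing metathesis of F5 with the second-generation Grubbs catalyst closes C8=C9 to 28.
- The price is that C1 relative to C5 then rests on acyclic facial control and enolate geometry, so diastereomers would have to be separated.

**Step 12.** Two processes can fail: facial selectivity at C8 can be modest because a silyl ether does not chelate well, and the hindered bromomagnesium alkoxide may close the seven-membered lactone slowly, allowing 1,4-addition or acyl migration to compete. Fallback for the closure, from 22 back to 25: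
- Quench at −78 °C to isolate phenyl (2R,3S,4S,6R)-4-(tert-butyldimethylsilyloxy)-6-hydroxy-8-[(4-methoxybenzyl)oxy]-2,6-dimethyl-3-(2-methyl-1,3-dioxolan-2-yl)oct-7-ynoate F6.
- Semi-hydrogenate over Pd/CaCO3/Pb(OAc)2 to the (Z)-oct-7-enoate, phenyl (2R,3S,4S,6R,7Z)-4-(tert-butyldimethylsilyloxy)-6-hydroxy-8-[(4-methoxybenzyl)oxy]-2,6-dimethyl-3-(2-methyl-1,3-dioxolan-2-yl)oct-7-enoate F7.
- Saponify with LiOH to (2R,3S,4S,6R,7Z)-4-(tert-butyldimethylsilyloxy)-6-hydroxy-8-[(4-methoxybenzyl)oxy]-2,6-dimethyl-3-(2-methyl-1,3-dioxolan-2-yl)oct-7-enoic acid F8, handled as its triethylammonium salt.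
- Lactonise through a mixed anhydride (2-methyl-6-nitrobenzoic anhydride, DMAP, Et3N) to 25.

**Step 11.** Palladium-catalysed acylation with an alkoxyethynylzinc reagent may be slow or may degrade the electron-rich alkyne, and the alkoxy ynone is an electrophile that can decompose on handling. Fallback, from 15 back to 22, by addition and oxidation instead of acylation:
- Reduce 15 through its isobutyl mixed anhydride with NaBH4 to phenyl (2R,3S,4S)-4-(tert-butyldimethylsilyloxy)-6-hydroxy-2-methyl-3-(2-methyl-1,3-dioxolan-2-yl)hexanoate F9.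
- Oxidise with Dess–Martin periodinane to phenyl (2R,3S,4S)-4-(tert-butyldimethylsilyloxy)-2-methyl-3-(2-methyl-1,3-dioxolan-2-yl)-6-oxohexanoate F10.
- Add acetylide 20 at −78 °C (aldehyde before aryl ester) to give phenyl (2R,3S,4S)-4-(tert-butyldimethylsilyloxy)-6-hydroxy-8-[(4-methoxybenzyl)oxy]-2-methyl-3-(2-methyl-1,3-dioxolan-2-yl)oct-7-ynoate F11 (C6 epimers of the chain, inconsequential).
- Oxidise with MnO2 to 22.

**Step 19.** The isopropyl reagent can reduce the hindered ketone by β-hydride transfer or enolise it, and facial selectivity may be eroded by the C6 silyloxy group on the β face. Fallback, from 32 back to 33: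
- Add isopropenylmagnesium bromide with CeCl3 (no β-hydrogen, smaller) to give (1R,4S,5S,6S,10S)-6-(tert-butyldimethylsilyloxy)-2,4-dihydroxy-10-[(4-methoxybenzyl)oxy]-1,8-dimethyl-4-(prop-1-en-2-yl)bicyclo[5.3.0]dec-8-ene F12 (skeleton numbering; same spatial arrangement at C4).
- Hydrogenate the 1,1-disubstituted alkene selectively with RhCl(PPh3)3 to 33.

## Further compounds

F1 | step 14 | (2R,3S,4S)-4-(tert-butyldimethylsilyloxy)-2,6-dimethyl-3-(2-methyl-1,3-dioxolan-2-yl)hept-6-enoic acid | C=C(C)C[C@H](O[Si](C)(C)C(C)(C)C)[C@@H](C1(C)OCCO1)[C@@H](C)C(=O)O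
F2 | step 14 | 3-[(4-methoxybenzyl)oxy]prop-2-yn-1-ol | COc1ccc(COC#CCO)cc1
F3 | step 14 | (Z)-3-[(4-methoxybenzyl)oxy]prop-2-en-1-ol | COc1ccc(CO/C=C\CO)cc1
F4 | step 14 | (Z)-3-[(4-methoxybenzyl)oxy]prop-2-en-1-yl (2R,3S,4S)-4-(tert-butyldimethylsilyloxy)-2,6-dimethyl-3-(2-methyl-1,3-dioxolan-2-yl)hept-6-enoate | C=C(C)C[C@H](O[Si](C)(C)C(C)(C)C)[C@@H](C1(C)OCCO1)[C@@H](C)C(=O)OC/C=C\OCc1ccc(OC)cc1
F5 | step 14 | diene acid, 28 opened between C8 and C9 (C10 vinyl and C8 isopropenyl termini) | CC(C)(C)[Si](C)(C)O[C@@H](CC(C)=C)[C@@H](C1(C)OCCO1)[C@](C)(C(=O)O)[C@@H](OCc1ccc(OC)cc1)C=C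
F6 | step 12 | phenyl (2R,3S,4S,6R)-4-(tert-butyldimethylsilyloxy)-6-hydroxy-8-[(4-methoxybenzyl)oxy]-2,6-dimethyl-3-(2-methyl-1,3-dioxolan-2-yl)oct-7-ynoate | COc1ccc(COC#C[C@](C)(O)C[C@H](O[Si](C)(C)C(C)(C)C)[C@@H](C2(C)OCCO2)[C@@H](C)C(=O)Oc2ccccc2)cc1
F7 | step 12 | phenyl (2R,3S,4S,6R,7Z)-4-(tert-butyldimethylsilyloxy)-6-hydroxy-8-[(4-methoxybenzyl)oxy]-2,6-dimethyl-3-(2-methyl-1,3-dioxolan-2-yl)oct-7-enoate | COc1ccc(CO/C=C\[C@](C)(O)C[C@H](O[Si](C)(C)C(C)(C)C)[C@@H](C2(C)OCCO2)[C@@H](C)C(=O)Oc2ccccc2)cc1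
F8 | step 12 | (2R,3S,4S,6R,7Z)-4-(tert-butyldimethylsilyloxy)-6-hydroxy-8-[(4-methoxybenzyl)oxy]-2,6-dimethyl-3-(2-methyl-1,3-dioxolan-2-yl)oct-7-enoic acid | COc1ccc(CO/C=C\[C@](C)(O)C[C@H](O[Si](C)(C)C(C)(C)C)[C@@H](C2(C)OCCO2)[C@@H](C)C(=O)O)cc1
F9 | step 11 | phenyl (2R,3S,4S)-4-(tert-butyldimethylsilyloxy)-6-hydroxy-2-methyl-3-(2-methyl-1,3-dioxolan-2-yl)hexanoate | OCC[C@H](O[Si](C)(C)C(C)(C)C)[C@@H](C1(C)OCCO1)[C@@H](C)C(=O)Oc1ccccc1
F10 | step 11 | phenyl (2R,3S,4S)-4-(tert-butyldimethylsilyloxy)-2-methyl-3-(2-methyl-1,3-dioxolan-2-yl)-6-oxohexanoate | O=CC[C@H](O[Si](C)(C)C(C)(C)C)[C@@H](C1(C)OCCO1)[C@@H](C)C(=O)Oc1ccccc1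
F11 | step 11 | phenyl (2R,3S,4S)-4-(tert-butyldimethylsilyloxy)-6-hydroxy-8-[(4-methoxybenzyl)oxy]-2-methyl-3-(2-methyl-1,3-dioxolan-2-yl)oct-7-ynoate (C6 epimers) | COc1ccc(COC#CC(O)C[C@H](O[Si](C)(C)C(C)(C)C)[C@@H](C2(C)OCCO2)[C@@H](C)C(=O)Oc2ccccc2)cc1
F12 | step 19 | (1R,4S,5S,6S,10S)-6-(tert-butyldimethylsilyloxy)-2,4-dihydroxy-10-[(4-methoxybenzyl)oxy]-1,8-dimethyl-4-(prop-1-en-2-yl)bicyclo[5.3.0]dec-8-ene (skeleton numbering; C2 epimers) | CC(C)(C)[Si](C)(C)O[C@H]1CC(C)=C[C@H](OCc2ccc(OC)cc2)[C@@]3(C)C(O)C[C@@](O)(C(C)=C)[C@H]13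
A1 | alternative 1 | 2-diazocyclohexanone carrying C1 (methyl, benzyloxymethyl), C2 silyl ether and C4 (silyloxy, isopropyl) | O=C1C(=[N+]=[N-])[C@](O[Si](CC)(CC)CC)(C(C)C)C[C@H](O[Si](C)(C)C(C)(C)C)[C@]1(C)COCc1ccccc1
A2 | alternative 1 | ring A cyclopentane methyl ester (C6 ester on C5) | COC(=O)[C@H]1[C@](O[Si](CC)(CC)CC)(C(C)C)C[C@H](O[Si](C)(C)C(C)(C)C)[C@]1(C)COCc1ccccc1
A3 | alternative 2 | methyl 2-diazo-2-(cyclopent-1-enyl)acetate carrying the ring A substituents | COC(=O)C(=[N+]=[N-])C1=C(C)[C@@H](O[Si](C)(C)C(C)(C)C)C[C@@]1(O[Si](CC)(CC)CC)C(C)C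
A4 | alternative 2 | (E)-triethyl[(3-methylbuta-1,3-dien-1-yl)oxy]silane | C=C(C)/C=C/O[Si](CC)(CC)CC
A5 | alternative 2 | bicyclic cycloheptadiene ester (C5=C6 ester, C8=C9, C10 oxygen trans to the C1 methyl) | COC(=O)C1=C2[C@](O[Si](CC)(CC)CC)(C(C)C)C[C@H](O[Si](C)(C)C(C)(C)C)[C@]2(C)[C@H](O[Si](CC)(CC)CC)C=C(C)C1
A6 | alternative 3 | cyclopentyl methyl ketone carrying the (Z)-3-iodobut-2-enyl C10 ether side chain | I/C(C)=C\[C@H](OCc1ccc(OC)cc1)[C@@]2(C)[C@@H](O[Si](C)(C)C(C)(C)C)C[C@@](O[Si](CC)(CC)CC)(C(C)C)[C@@H]2C(C)=O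
A7 | alternative 3 | bicyclic β,γ-unsaturated C6 ketone with C8=C9 | O=C1CC(C)=C[C@H](OCc3ccc(OC)cc3)[C@@]2(C)[C@@H](O[Si](C)(C)C(C)(C)C)C[C@@](O[Si](CC)(CC)CC)(C(C)C)[C@H]12
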